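Daucane numbering is used throughout: C1 = angular C–CH3, C2, C3, C4 = C(OH)iPr, C5 = ring-fusion CH, C6 = CH–OBz, C7=C8(CH3), C9 = C=O, C10 = CH–OH. In this numbering the target is 1S,4R,5S,6S,10R.

Assumption: the bis(oxazoline) enantiomer that gives the (8aR)-azulenone in step 3 is the one used. Both antipodes are commercial, so the other is taken if the sense of induction is reversed.

## Retrosynthetic overview

1. The target comes from ketol epimerisation at C10 and benzoylation at C6. The 6-OH and C7=C8 come from E1cB opening of a β,γ-epoxy ketone, and the 10-O comes from a Rubottom oxidation.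
2. The angular CH3 at C1 comes from an alkoxide-directed conjugate addition to a dienone. The C4(OH)iPr unit comes from an organocerium addition to a cyclopentanone.
3. The five- and seven-membered rings form together in one intramolecular Buchner reaction of an aryl diazoketone. The arene supplies C1, C6–C10, the C8 methyl and the C9 oxygen.
4. The diazoketone comes from diazo transfer on a 4-arylbutan-2-one, which comes from Heck arylation of but-3-en-2-ol.

## Route

Step 1
Reactants: 1 4-bromo-2-methoxy-1-methylbenzene; 2 but-3-en-2-ol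
Product: 3 4-(3-methoxy-4-methylphenyl)butan-2-one
Conditions: Pd(OAc)2 (1 mol %), P(o-tol)3, Bu4NCl, NaHCO3, DMF, 110 °C
Reagents that add atoms: none
Why: Heck arylation of an allylic alcohol, in which carbopalladation at the terminal carbon, β-hydride elimination toward the carbinol and enol–ketone tautomerisation give the saturated aryl ketone directly, with no stereocentre formed.

Step 2
Reactants: 3 4-(3-methoxy-4-methylphenyl)butan-2-one
Product: 5 1-diazo-4-(3-methoxy-4-methylphenyl)butan-2-one, via trifluoroacetyl diketone 4 (not isolated)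
Conditions: LiHMDS, THF, −78 °C; CF3CO2CH2CF3; 5 % HCl work-up; crude + MsN3, Et3N, H2O (1 equiv), MeCN, rt
Reagents that add atoms: 2,2,2-trifluoroethyl trifluoroacetate O=C(OCC(F)(F)F)C(F)(F)F (CF3CO, in 4 only); methanesulfonyl azide CS(=O)(=O)N=[N+]=[N-]
Why: Danheiser detrifluoroacetylative diazo transfer, in which the kinetic CH3 enolate is trifluoroacetylated and the activated 1,3-diketone takes N2 from the azide and passes CF3CO to the sulfonamide, with no stereocentre formed.

Step 3 (key step)
Reactants: 5 1-diazo-4-(3-methoxy-4-methylphenyl)butan-2-one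
Product: 7 (8aR)-5-methoxy-6-methyl-3,8a-dihydroazulen-1(2H)-one, via norcaradiene tautomer 6 (not isolated)
Conditions: [Cu(MeCN)4]PF6 (5 mol %), Ph-box (6 mol %), NaBArF (6 mol %), CH2Cl2, reflux, slow addition; basic alumina
Reagents that add atoms: none
Why: Asymmetric intramolecular Buchner reaction, in which the copper carbene adds to the ipso/ortho bond whose ortho carbon is para to OMe and unflanked, closing the cyclopentanone and a cyclopropane at once (6), and disrotatory 6π opening turns the benzene ring into the cycloheptatriene, so both carbocycles arise in one operation and C5 (8aR) is set by the ligand.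

Step 4
Reactants: 7 (8aR)-5-methoxy-6-methyl-3,8a-dihydroazulen-1(2H)-one
Product: 9 (1R,8aR)-1-hydroxy-6-methyl-1-(propan-2-yl)-2,3,6,8a-tetrahydroazulen-5(1H)-one (C8 epimers, daucane 4R,5R), via tertiary alcohol dienol ether 8 (not isolated)
Conditions: i-PrMgCl, anhydrous CeCl3, THF, −78 °C; then 0.5 M HCl, THF, 0 °C, 15 min
Reagents that add atoms: isopropylmagnesium chloride CC(C)[Mg]Cl; water O
Why: Imamoto organocerium 1,2-addition (non-basic, so C5–H is not enolised) occurs on the carbonyl face that carries H5, anti to the C6 arm of the folded seven-membered ring, which places iPr cis and OH trans to H5 (4R), and the dilute-acid quench hydrolyses the methyl dienol ether by kinetic α-protonation at C8 to the β,γ-unsaturated ketone.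

Step 5
Reactants: 9 hydroxy dienone
Product: 10 (1R,3aR,8aR)-3a,6-dimethyl-1-(propan-2-yl)-5-(triethylsilyloxy)-1,2,3,3a,6,8a-hexahydroazulen-1-ol (trans-fused, CH3 cis to 4-OH)
Conditions: MeMgBr (4 equiv), CuBr·SMe2 (30 mol %), THF–Me2S, −40 to −10 °C; then Et3SiCl, Et3N, DMPU, −40 °C to rt; pH 7 buffer
Reagents that add atoms: methylmagnesium bromide C[Mg]Br; chlorotriethylsilane CC[Si](Cl)(CC)CC
Why: Copper-catalysed conjugate addition with regiospecific enolate silylation, in which the C4 magnesium alkoxide binds the methylmetal reagent and delivers CH3 to C1 through a six-membered array on the oxygen-bearing face while the isopropyl group screens the other face (alkoxide-directed 1,4-addition), giving CH3 cis to 4-OH and trans to H5.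

Step 6
Reactants: 10 silyl enol ether
Product: 12 (1S,4R,5S,6S,10S)-4,6-dihydroxy-10-(triethylsilyloxy)dauc-7-en-9-one, via epoxy silyloxy ketone 11 (not isolated)
Conditions: m-CPBA (2.3 equiv), NaHCO3, CH2Cl2, −20 °C to rt; Na2S2O3/NaHCO3 wash; crude + DBU, CH2Cl2, 0 °C
Reagents that add atoms: m-CPBA OOC(=O)c1cccc(Cl)c1
Why: Rubottom oxidation of the silyl enol ether (the 1,4-silyl shift leaves C10–OTES) and Prilezhaev epoxidation of C6=C7 both occur on the face opposite the axial angular methyl, and DBU then opens the β,γ-epoxy ketone by E1cB to the γ-hydroxy enone, which sets 6S, erases C8 and leaves C10 as the axial epimer.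

Step 7
Reactants: 12 γ-hydroxy enone
Product: 13 (1S,4R,5S,6S,10S)-6-benzoyloxy-4-hydroxy-10-(triethylsilyloxy)dauc-7-en-9-one
Conditions: BzCl, DMAP, pyridine, CH2Cl2, 0 °C to rt
Reagents that add atoms: benzoyl chloride O=C(Cl)c1ccccc1
Why: DMAP-catalysed acylation reaches only the free secondary allylic 6-OH because the C10 oxygen is silylated and the 4-OH is tertiary and flanked by isopropyl, and no stereocentre is touched.

Step 8
Reactants: 13 benzoate
Product: 15 (1S,4R,5S,6S,10R)-6-benzoyloxy-4,10-dihydroxydauc-7-en-9-one (target), via 10-epimer 14 (not isolated)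
Conditions: HF·pyridine, THF, 0 °C; NaHCO3 wash; then DBU (0.2 equiv), toluene, 40 °C
Reagents that add atoms: none
Why: Fluoride desilylation followed by base-mediated α-ketol epimerisation through the enediolate, in which reprotonation of C10 from the open face opposite the angular methyl and the coplanar OH···O=C hydrogen bond favour the pseudo-equatorial 10R alcohol, and the conjugated C9 ketone is the more stable ketol tautomer.

## Compound list

1 | 4-bromo-2-methoxy-1-methylbenzene | Cc1ccc(Br)cc1OC | starting material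
2 | but-3-en-2-ol | CC(O)C=C | starting material
3 | 4-(3-methoxy-4-methylphenyl)butan-2-one | CC(=O)CCc1ccc(C)c(OC)c1 | intermediate
4 | 1,1,1-trifluoro-6-(3-methoxy-4-methylphenyl)hexane-2,4-dione | O=C(CC(=O)C(F)(F)F)CCc1ccc(C)c(OC)c1 | intermediate
5 | 1-diazo-4-(3-methoxy-4-methylphenyl)butan-2-one | [N-]=[N+]=CC(=O)CCc1ccc(C)c(OC)c1 | intermediate
6 | norcaradiene tautomer (cyclopropane C1–C5–C6) | O=C1CC[C@@]23C=C(OC)C(C)=C[C@@H]2[C@@H]13 | intermediate
7 | (8aR)-5-methoxy-6-methyl-3,8a-dihydroazulen-1(2H)-one | CC1=C(OC)C=C2CCC(=O)[C@@H]2C=C1 | intermediate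
8 | (1R,8aR)-5-methoxy-6-methyl-1-(propan-2-yl)-1,2,3,8a-tetrahydroazulen-1-ol | CC1=C(OC)C=C2CC[C@@](O)(C(C)C)[C@@H]2C=C1 | intermediate
9 | (1R,8aR)-1-hydroxy-6-methyl-1-(propan-2-yl)-2,3,6,8a-tetrahydroazulen-5(1H)-one | CC1C(=O)C=C2CC[C@@](O)(C(C)C)[C@@H]2C=C1 | intermediate
10 | trans-fused C9 triethylsilyl enol ether | CC1C(O[Si](CC)(CC)CC)=C[C@@]2(C)CC[C@@](O)(C(C)C)[C@@H]2C=C1 | intermediate
11 | 6,7-epoxy-10-(triethylsilyloxy) ketone (both oxygens on the H5 face) | CC1C(=O)[C@@H](O[Si](CC)(CC)CC)[C@@]2(C)CC[C@@](O)(C(C)C)[C@@H]2[C@H]3O[C@@H]13 | intermediate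
12 | 4,6-dihydroxy-10-(triethylsilyloxy)dauc-7-en-9-one (10S) | CC1=C[C@H](O)[C@@H]2[C@](C)(CC[C@@]2(O)C(C)C)[C@H](O[Si](CC)(CC)CC)C1=O | intermediate
13 | 6-benzoate of 12 | CC1=C[C@H](OC(=O)c2ccccc2)[C@@H]2[C@](C)(CC[C@@]2(O)C(C)C)[C@H](O[Si](CC)(CC)CC)C1=O | intermediate
14 | 10-epimer of the target | CC1=C[C@H](OC(=O)c2ccccc2)[C@@H]2[C@](C)(CC[C@@]2(O)C(C)C)[C@H](O)C1=O | intermediate
15 | CNP0363736.1 | CC1=C[C@H](OC(=O)c2ccccc2)[C@@H]2[C@](C)(CC[C@@]2(O)C(C)C)[C@@H](O)C1=O | target

## Step count and risks

Total step count: 8. Longest linear sequence: 8.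

**Step 3.** The electron-rich arene may divert to a 2-tetralone by aromatic substitution, the carbene may add at the ortho carbon next to OMe, or the ee may be modest.
Fallback, from 5 back to 7: run the ring expansion with achiral Rh2(OAc)4 to give racemic 5-methoxy-6-methyl-3,8a-dihydroazulen-1(2H)-one F1. Then use a ketoreductase (or CBS/borane) kinetic resolution that reduces the 8aS ketone to (1R,8aS)-5-methoxy-6-methyl-1,2,3,8a-tetrahydroazulen-1-ol F2. The unreacted 8aR ketone 7 is recovered by chromatography.

**Step 5.** Fused enones normally take the angular methyl cis to the ring-fusion hydrogen, which is the opposite of what this route needs. The reagent may also enolise C8–H or C5–H, and the alkoxide can fragment by vinylogous retro-aldol.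
Fallback, from 9 back to 10:
- Luche reduction, with hydride arriving on the H5 face, gives the 9-alcohol with OH on the 4-OH face, F3.
- Hydroxyl-directed Simmons–Smith cyclopropanation (Et2Zn, CH2I2) of C1=C10, syn to both hydroxyls, gives the cyclopropyl carbinol F4.
- Dess–Martin oxidation gives the cyclopropyl ketone F5.
- After LiHMDS has masked the 4-OH, Li/NH3 cleaves the exocyclic C10–CH2 bond, which overlaps best with the carbonyl. This leaves the angular CH3 and the regiospecific C9/C10 enolate, which Et3SiCl traps as 10.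

**Step 8.** The equilibrium may be slow because the equatorial C10–H is poorly aligned for removal, or incomplete, and DBU may also deprotonate at the γ position.
Fallback, from 14 back to 15: Dess–Martin oxidation of the ketol gives the 6-benzoyloxy-4-hydroxydauc-7-ene-9,10-dione F6. Hydride (Zn(BH4)2, Et2O, −78 °C) then attacks the non-conjugated C10 carbonyl from the face opposite the angular methyl, which places the 10-OH cis to CH3 as in 15.

## Further compounds

F1 | step 3 | rac-5-methoxy-6-methyl-3,8a-dihydroazulen-1(2H)-one | CC1=C(OC)C=C2CCC(=O)C2C=C1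
F2 | step 3 | (1R,8aS)-5-methoxy-6-methyl-1,2,3,8a-tetrahydroazulen-1-ol | CC1=C(OC)C=C2CC[C@@H](O)[C@H]2C=C1
F3 | step 5 | 9-alcohol of 9 (9-OH on the 4-OH face) | CC1[C@H](O)C=C2CC[C@@](O)(C(C)C)[C@@H]2C=C1
F4 | step 5 | 1,10-methano (cyclopropyl) diol | CC1[C@H](O)[C@@H]3C[C@@]32CC[C@@](O)(C(C)C)[C@@H]2C=C1
F5 | step 5 | 1,10-methano (cyclopropyl) 9-ketone | CC1C(=O)[C@@H]3C[C@@]32CC[C@@](O)(C(C)C)[C@@H]2C=C1
F6 | step 8 | 6-benzoyloxy-4-hydroxydauc-7-ene-9,10-dione | CC1=C[C@H](OC(=O)c2ccccc2)[C@@H]2[C@](C)(CC[C@@]2(O)C(C)C)C(=O)C1=O
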